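**Retrosynthetic overview**
- The target is the bis-O-benzyl lactone after hydrogenolysis; benzyl ethers on O5 and O7 leave only the phenol next to the ketone free, which fixes which oxygen becomes the lactone oxygen.
- C4–C4a bond and lactone ring: intramolecular, invertive Friedel–Crafts displacement of a benzylic acetate by the arene of an aryl (R)-3-acetoxy-3-phenylpropanoate (new step).
- C3–C4 bond and aryl ester: photochemical Wolff rearrangement of the diazoketone from (S)-O-acetylmandelic acid (retention), with the ketene trapped by the free phenol.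
- Phenol partner: Friedel–Crafts acylation of phloroglucinol with 3-phenylpropanoyl chloride, then selective bis-benzylation.
- Ring order: the aromatic ring is bought; the lactone is the only ring made, in the penultimate step.

Assumption: CNP0321593.1 is the (4S) enantiomer, as the SMILES specifies (CIP order at C4: C4a > phenyl > C3 > H).

**Step 1**
Reactants: 1 phloroglucinol; 2 3-phenylpropanoyl chloride
Product: 3 3-phenyl-1-(2,4,6-trihydroxyphenyl)propan-1-one
Conditions: AlCl3 (3.5 equiv), PhNO2/CH2Cl2, 0 to 60 °C; then 1 M HCl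
Reagents that add atoms: none
Why: Friedel–Crafts acylation; the three ring CH positions of 1 are equivalent, so one regioisomer forms, and the new acyl group deactivates the ring against a second acylation.

**Step 2**
Reactants: 3 3-phenyl-1-(2,4,6-trihydroxyphenyl)propan-1-one
Product: 4 1-[2,4-bis(benzyloxy)-6-hydroxyphenyl]-3-phenylpropan-1-one
Conditions: BnBr (2.1 equiv), K2CO3 (2.2 equiv), acetone, reflux
Reagents that add atoms: benzyl bromide, BrCc1ccccc1
Why: Williamson ether synthesis; the hydroxyl hydrogen-bonded to the ketone is the least acidic and least nucleophilic, so it stays free, and either ortho hydroxyl gives the same compound by symmetry.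

**Step 3**
Reactants: 5 (S)-O-acetylmandelic acid
Product: 7 (1S)-3-diazo-2-oxo-1-phenylpropyl acetate, via (2S)-2-acetoxy-2-phenylacetyl chloride 6 (not isolated)
Conditions: (COCl)2 (1.2 equiv), DMF (cat.), CH2Cl2, 0 °C to rt; evaporate; Me3SiCHN2 (2.2 equiv), THF/MeCN 1:1, 0 °C
Reagents that add atoms: trimethylsilyldiazomethane, C[Si](C)(C)C=[N+]=[N-] (CHN2 carbon and both nitrogens of 7); oxalyl chloride, O=C(Cl)C(=O)Cl (chlorine of 6 only)
Why: Acid chloride formation followed by C-acylation of the diazomethane equivalent (first half of an Arndt–Eistert homologation); no amine base is present, so the α-stereocenter bought in 5 is not epimerised.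

**Step 4**
Reactants: 7 (1S)-3-diazo-2-oxo-1-phenylpropyl acetate (1.5 equiv, added slowly); 4 1-[2,4-bis(benzyloxy)-6-hydroxyphenyl]-3-phenylpropan-1-one
Product: 9 3,5-bis(benzyloxy)-2-(3-phenylpropanoyl)phenyl (3R)-3-acetoxy-3-phenylpropanoate, via (1R)-3-oxo-1-phenylprop-2-en-1-yl acetate 8 (not isolated)
Conditions: hν (450 nm LEDs), toluene, 30 °C, argon, no base
Reagents that add atoms: none
Why: Photochemical Wolff rearrangement: the CH(OAc)Ph group migrates to the carbene carbon with retention, forming the C3–C4 bond, and the slowly generated ketene 8 is trapped by the only free phenol of 4. At 450 nm only the diazoketone absorbs, which spares the aryl ketone and benzyl ethers from photo-Fries and Norrish–Yang reactions, and the base-free medium avoids β-elimination of acetate. (The descriptor changes from S to R only because CH2 ranks below phenyl.)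

**Step 5**
Reactants: 9 3,5-bis(benzyloxy)-2-(3-phenylpropanoyl)phenyl (3R)-3-acetoxy-3-phenylpropanoate
Product: 10 (4S)-5,7-bis(benzyloxy)-4-phenyl-8-(3-phenylpropanoyl)-3,4-dihydro-2H-chromen-2-one
Conditions: Me3SiOTf (20 mol %), 4 Å MS, CH2Cl2 (0.02 M), −78 to −30 °C
Reagents that add atoms: none
Why: Proposed new method: a Lewis-acid-triggered, stereoinvertive 6-exo-tet Friedel–Crafts displacement of a secondary benzylic acetate by a tethered arene. Me3SiOTf silylates the acetate carbonyl; the β-aryloxycarbonyl group inductively disfavours a free benzylic cation; and the only free ring carbon ortho to the ester oxygen (activated ortho and para by the two benzyloxy groups) is held in a six-membered array. It should therefore attack C4 anti to the departing acetate within the contact ion pair in non-ionising CH2Cl2 at low temperature, forming C4–C4a and the lactone ring with inversion ((R)-9 to (S)-10). The closest known reaction types are the SN2-type Friedel–Crafts openings of enantiopure styrene oxide and N-sulfonyl-2-arylaziridines by electron-rich arenes and the invertive Friedel–Crafts alkylation of arenes with lactate sulfonates.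

**Step 6**
Reactants: 10 (4S)-5,7-bis(benzyloxy)-4-phenyl-8-(3-phenylpropanoyl)-3,4-dihydro-2H-chromen-2-one
Product: 11 (4S)-5,7-dihydroxy-4-phenyl-8-(3-phenylpropanoyl)-3,4-dihydro-2H-chromen-2-one (CNP0321593.1)
Conditions: H2 (1 atm), 10% Pd/C, EtOAc, rt; filter, crystallise
Reagents that add atoms: none
Why: Hydrogenolysis of the two benzyl aryl ethers; the neutral, non-nucleophilic medium does not open the lactone (opening would let it re-close on the other phenol), and C4 has no pathway to epimerise.

**Compound list**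
1 | phloroglucinol (benzene-1,3,5-triol) | Oc1cc(O)cc(O)c1 | starting material
2 | 3-phenylpropanoyl chloride | O=C(Cl)CCc1ccccc1 | starting material
3 | 3-phenyl-1-(2,4,6-trihydroxyphenyl)propan-1-one | O=C(CCc1ccccc1)c1c(O)cc(O)cc1O | intermediate
4 | 1-[2,4-bis(benzyloxy)-6-hydroxyphenyl]-3-phenylpropan-1-one | O=C(CCc1ccccc1)c1c(O)cc(OCc2ccccc2)cc1OCc1ccccc1 | intermediate
5 | (S)-O-acetylmandelic acid, (2S)-2-acetoxy-2-phenylacetic acid | CC(=O)O[C@@H](c1ccccc1)C(=O)O | starting material
6 | (2S)-2-acetoxy-2-phenylacetyl chloride | CC(=O)O[C@@H](c1ccccc1)C(=O)Cl | intermediate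
7 | (1S)-3-diazo-2-oxo-1-phenylpropyl acetate | CC(=O)O[C@@H](c1ccccc1)C(=O)C=[N+]=[N-] | intermediate
8 | (1R)-3-oxo-1-phenylprop-2-en-1-yl acetate (ketene) | CC(=O)O[C@@H](c1ccccc1)C=C=O | intermediate
9 | 3,5-bis(benzyloxy)-2-(3-phenylpropanoyl)phenyl (3R)-3-acetoxy-3-phenylpropanoate | CC(=O)O[C@@H](c1ccccc1)CC(=O)Oc1cc(OCc2ccccc2)cc(OCc2ccccc2)c1C(=O)CCc1ccccc1 | intermediate
10 | (4S)-5,7-bis(benzyloxy)-4-phenyl-8-(3-phenylpropanoyl)-3,4-dihydro-2H-chromen-2-one | O=C1C[C@@H](c2ccccc2)c2c(OCc3ccccc3)cc(OCc3ccccc3)c(C(=O)CCc3ccccc3)c2O1 | intermediate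
11 | (4S)-5,7-dihydroxy-4-phenyl-8-(3-phenylpropanoyl)-3,4-dihydro-2H-chromen-2-one | O=C1C[C@@H](c2ccccc2)c2c(O)cc(O)c(C(=O)CCc3ccccc3)c2O1 | target

**Step count**
Total: 6 steps. Longest linear sequence: 5 steps (1 to 3 to 4 to 9 to 10 to 11); the branch 5 to 7 is one step.

**Steps most likely to fail, with fallbacks**

Step 5 (the proposed new cyclisation). The risks are ionisation to a free benzylic cation, which would erode the ee, and elimination to the aryl cinnamate; the ee of 10 must be checked by chiral HPLC against a racemate. The fallback sets out from 4 and comes back at 10, using known chemistry with a bought epoxide: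
- 4 is esterified with potassium (2R,3S)-3-phenyloxirane-2-carboxylate (bought; [K+].[O-]C(=O)[C@@H]1O[C@H]1c1ccccc1) using EDC·HCl and DMAP in CH2Cl2, giving 3,5-bis(benzyloxy)-2-(3-phenylpropanoyl)phenyl (2R,3S)-3-phenyloxirane-2-carboxylate F1.
- BF3·OEt2 in CH2Cl2 at −40 °C effects the intramolecular epoxide–arene Friedel–Crafts cyclisation, the arene opening the benzylic epoxide carbon with inversion, giving (3R,4S)-5,7-bis(benzyloxy)-3-hydroxy-4-phenyl-8-(3-phenylpropanoyl)-3,4-dihydro-2H-chromen-2-one F2.
- The superfluous 3-hydroxyl is removed by Barton–McCombie deoxygenation: PhOC(S)Cl and DMAP give O-[(3R,4S)-5,7-bis(benzyloxy)-2-oxo-4-phenyl-8-(3-phenylpropanoyl)-3,4-dihydro-2H-chromen-3-yl] O-phenyl carbonothioate F3, and Bu3SnH with AIBN in toluene at 80 °C then gives 10.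

Step 4 (Wolff rearrangement and ketene capture). The hydrogen-bonded phenol of 4 may trap the ketene too slowly, so that ketene dimerisation or hydrolysis wins. The fallback sets out from 4 and comes back at 9, with no photochemistry and no diazo compound: bought (R)-3-hydroxy-3-phenylpropanoic acid (O[C@@H](c1ccccc1)CC(=O)O) is acetylated with Ac2O and pyridine to (3R)-3-acetoxy-3-phenylpropanoic acid F4, which is coupled to 4 by Steglich esterification (DCC, 5 mol % DMAP, CH2Cl2, 0 °C) to give 9.

Step 2 (selective bis-benzylation). Over-alkylation or C-benzylation of the electron-rich ring may lower the yield. The fallback sets out from 3 and comes back at 4: exhaustive benzylation (excess BnBr, K2CO3, DMF, 60 °C) gives 3-phenyl-1-[2,4,6-tris(benzyloxy)phenyl]propan-1-one F5, and BCl3 (1.0 equiv, CH2Cl2, −78 °C) then removes only the benzyl group ortho to the ketone by chelation-controlled cleavage, giving 4.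

**Further compounds**
F1 | step 5 | 3,5-bis(benzyloxy)-2-(3-phenylpropanoyl)phenyl (2R,3S)-3-phenyloxirane-2-carboxylate | O=C(Oc1cc(OCc2ccccc2)cc(OCc2ccccc2)c1C(=O)CCc1ccccc1)[C@@H]1O[C@H]1c1ccccc1
F2 | step 5 | (3R,4S)-5,7-bis(benzyloxy)-3-hydroxy-4-phenyl-8-(3-phenylpropanoyl)-3,4-dihydro-2H-chromen-2-one | O=C1[C@H](O)[C@@H](c2ccccc2)c2c(OCc3ccccc3)cc(OCc3ccccc3)c(C(=O)CCc3ccccc3)c2O1
F3 | step 5 | O-[(3R,4S)-5,7-bis(benzyloxy)-2-oxo-4-phenyl-8-(3-phenylpropanoyl)-3,4-dihydro-2H-chromen-3-yl] O-phenyl carbonothioate | O=C1[C@H](OC(=S)Oc2ccccc2)[C@@H](c2ccccc2)c2c(OCc3ccccc3)cc(OCc3ccccc3)c(C(=O)CCc3ccccc3)c2O1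
F4 | step 4 | (3R)-3-acetoxy-3-phenylpropanoic acid | CC(=O)O[C@@H](c1ccccc1)CC(=O)O
F5 | step 2 | 3-phenyl-1-[2,4,6-tris(benzyloxy)phenyl]propan-1-one | O=C(CCc1ccccc1)c1c(OCc2ccccc2)cc(OCc2ccccc2)cc1OCc1ccccc1
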